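**One step.** In a one-step world, substrate and reagent give intermediate A and it falls back. The forward rate goes with c(substrate)·c(reagent), the back rate with c(intermediate A). Divide one by the other and time drops out: where they balance, c(intermediate A)/(c(substrate)·c(reagent)) stands still. Call this the binding quotient, the apparent equilibrium constant.

| flask | substrate | reagent | remark | time |
|---|---|---|---|---|
| elm | 0.058 M (in portions, 4) | 1.2 equiv | the very flask that is asked about, followed so far; portions every 2.0 min |  |
| maple | 0.039 M (in portions, 4) | 1.2 equiv | run made earlier; portions every 2.0 min |  |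
| flask | 0.058 M (in portions, 4) | 1.20 equiv | the portions of substrate follow each other after 2.0 min, the first at the start | 8.0 min |

| run | time / min | substrate / % | intermediate A / % | product / % |
|---|---|---|---|---|
| elm | 0.333 | 17.7 | 7.5 | 0.3 |
| elm | 0.833 | 14.3 | 10.8 | 0.3 |
| elm | 1.50 | 13.4 | 11.7 | 0 |
| elm | 2.50 | 30.3 | 18.2 | 0.4 |
| maple | 1.00 | 16.6 | 8.1 | 0 |
| maple | 3.00 | 32.8 | 16.1 | 0.4 |
| maple | 5.00 | 50.4 | 23.2 | 0 |
| maple | 8.00 | 68.0 | 29.3 | 0 |

(readings scatter by 0.3 percentage points)

* concentration of substrate at 8.0 min, in M
* concentration of intermediate A at 8.0 min, in M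



**First way.** Take elm at 1.50 min, the last reading before its second portion. The reagent lay there from the start, so c(reagent) is its charge less intermediate A. The quotient reads 13.9 M⁻¹.

**Second way.** The same reckoning on maple at 8.00 min reads 12.2 M⁻¹. The two part, so check the balances. Elm's sums to 25.1% against the 25.0% charged by then. Maple's falls short by 2.70%. If that material holds one reagent each, maple's reagent was overcounted, and its quotient becomes 12.6 M⁻¹. Elm's smaller readings, 13.4% and 11.7%, carry the same scatter of 0.3 percentage points, so part of the remaining gap may be scatter.

**My reckoning.** I carry the mean, the binding quotient 13.2 M⁻¹. With maple's shortfall applied to elm, solving the quotient puts 37.1% of the charge in intermediate A. That gives c(intermediate A) = 0.0215 M and c(substrate) = 0.0349 M.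

**The forecast.** It said “it should be close to equilibrium” and gave 0.0349 M substrate and 0.0211 M intermediate A. Its intermediate A lies 4.014 × 10⁻⁴ M below mine.

**The result.** Elm gives 0.0352 M substrate and 0.0203 M intermediate A, so the forecast held.

    intermediate C → intermediate D (k = 0.00790 s⁻¹)
    substrate + reagent ⇌ intermediate A (K = 13.0 M⁻¹, k = 0.380 M⁻¹ s⁻¹)
    intermediate B ⇌ intermediate C (K = 0.440, k = 0.0460 s⁻¹)
    reagent + intermediate A ⇌ intermediate B (K = 1.60 M⁻¹, k = 0.0200 M⁻¹ s⁻¹)
    intermediate D ⇌ product (K = 0.900, k = 0.00180 s⁻¹)

**Why it held.** In elm, c(reagent) is 0.0443 M, so the carried quotient predicts a ratio of intermediate A to substrate of 0.585, and the flask shows 0.577. The largest single effect on c(substrate) is the back reaction of intermediate A: the run without it ends at 0.00727 M, not 0.0352 M. In a neighbour flask charged with 0.23 M substrate at the same equivalents, 34.9% of the reagent stands free at 8.00 min, so the quotient predicts a ratio of 1.28, and that flask shows 1.25.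

(Readings and results are simulated on assumed constants; the scatter is artificial.)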